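I decide to stop following the target and freeze it, because the late ratio then needs one reckoning instead of two.

| flask | substrate | capture agent | remark | time |
|---|---|---|---|---|
| west | 2 M | 0.40 M | run made earlier |  |
| flask | 2.0 M | 0.200 M |  | 6.0 h |

west run (percent of the substrate charged)

| time / min | side product / % | target / % | substrate / % |
|---|---|---|---|
| 3.00 | 0.2 | 0.4 | 32.2 |
| 5.00 | 0.9 | 1.5 | 16.4 |
| 8.00 | 3.8 | 1.8 | 6.3 |
| 12.0 | 8.8 | 2.5 | 2.1 |
| 20.0 | 19.0 | 4.0 | 0.2 |
| 40.0 | 34.2 | 4.3 | 0 |

(scatter of a reading: 0.3 percentage points)

- ratio of side product to target at 5.0 min
- ratio of side product to target at 6.0 h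
- which of side product and target there is more of at 6.0 h

- no earlier run changes the charge of capture agent; that part of a forecast is a guess

In the west run the target reads 4.0% at 20.0 min and 4.3% at 40.0 min, a step of one scatter, and the substrate is already down to 0.2% at the first of these times. I call the mean of the two readings, 4.15% of the charge, the target ceiling: the level where the target stands late in the run, with the substrate at 0.2% or below.

The side product of the west run behaves otherwise: between the same two times it climbs from 19.0% to 34.2%, with the substrate reading 0.2% at the start of that climb, so something unseen still feeds it. Its slopes before and after 20.0 min have midpoints 14.0 min apart. If the slope falls exponentially, they give a lifetime of 27.1 min. That leaves a tail of 14.2% after the last reading, so the side product ends near 48.4%.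

Carrying both over to the flask unchanged is a guess, since no earlier run changes the capture agent. My late ratio, the selectivity, is then 11.7, with the side product ahead. The early ratio rests on two small readings, so I stake nothing on it.

The forecast gives 1.4 at 5.0 min (range 0.6 to 3) and 40 at 6.0 h (range 15 to 90), with the side product ahead. It reasons “If target scales with capture agent”, whereas I hold the target still.

The flask gives 0.970 at 5.0 min and 11.3 at 6.0 h, with 45.6% side product against 4.03% target, so the side product leads.

    substrate → intermediate A (k = 0.00307 s⁻¹)
    intermediate A ⇌ intermediate B (K = 3.08, k = 0.00276 s⁻¹)
    substrate → intermediate C (k = 0.00222 s⁻¹)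
    intermediate C → target (k = 2.35 × 10⁻⁴ s⁻¹)
    intermediate B ⇌ intermediate D (K = 0.747, k = 0.00341 s⁻¹)
    intermediate D → side product (k = 0.00365 s⁻¹)
    2 substrate → homo dimer (k = 4.20 × 10⁻⁴ M⁻¹ s⁻¹)
    intermediate C → decomposed reagent (k = 0.00189 s⁻¹)
    capture agent + intermediate D → trapped intermediate (k = 0.00259 M⁻¹ s⁻¹)

In the flask the target stands at 4.03% against the ceiling of 4.15%, and side product over ceiling gives 11.0. The flask's target is low partly because intermediate C also turns into decomposed reagent: without that step the flask's late ratio falls from 11.3 to 1.26, the largest single effect on it, though not the whole story. The capture agent acts on intermediate D, on the side product's branch. With 0.50 M of it, the neighbour flask keeps its target at 4.03% while its side product is 39.6%, so side product over ceiling gives 9.54 against its actual ratio of 9.84.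

The earlier runs and the new flask are simulated for an exercise, noise included.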